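**Retrosynthetic overview**
1. Feature: the oxolane O15–C1–C14–C13–C12 bridges the 14-membered carbocycle C1–C14, and C11, next to the ether carbon C12, carries the formate oxygen. This is the imprint of a 5-exo opening of an 11,12-epoxide by the C1 hydroxyl, so the oxolane is closed last, across the finished macrocycle; the formate follows.
2. Macrocycle (first ring): C5–C6 by intramolecular alkylation of a C6 α-sulfonyl carbanion with the C4–C5 vinyl epoxide; the sulfone is then converted into the C6 ketone and C11=C12 is epoxidised under reagent control.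
3. C2=C3: Julia–Kocienski olefination of a C2 tetrazolyl sulfone with (S)-2-methylglycidal (C3–C5, brings C4).
4. C1–C14: alkylation of the dioxolanone of (S)-2-hydroxy-3-methylbutanoic acid (C1, C2, isopropyl) with an E-homoallylic iodide. The iodide comes from (S)-citronellyl bromide (C6–C11, C8) by ozonolysis and cyclopropylcarbinyl–homoallyl rearrangement (C12–C14).
5. Ring order: carbocycle (step 15), oxirane (step 18), oxolane (step 19).

Key step: step 19

Remark: cembrane numbering (C1 bears the isopropyl group) is used for all intermediates.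
Assumption: (S)-citronellyl bromide is taken as purchased; made from (S)-citronellol by Appel bromination it would add one step.

**Route**

Step 1
Reactants: 1 (S)-citronellyl bromide
Product: 2 (S)-citronellyl phenyl sulfone
Conditions: PhSO2Na, Bu4NI (cat.), DMF, 60 °C
Reagents that add atoms: sodium benzenesulfinate, [Na+].[O-]S(=O)c1ccccc1
Why: SN2 S-alkylation of the sulfinate by the primary bromide should give the sulfone, which serves as the latent C6 acyl anion and tolerates every oxidation that follows; C8 is not touched.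

Step 2
Reactants: 2 (S)-citronellyl phenyl sulfone
Product: 4 (4S)-4-methyl-6-(phenylsulfonyl)hexanal, via secondary ozonide 3 (not isolated)
Conditions: O3, CH2Cl2, −78 °C; then PPh3, −78 °C → rt
Reagents that add atoms: ozone, [O-][O+]=O
Why: Ozonolysis with reductive work-up should cleave the only olefin and leave the C11 aldehyde; the sulfone is inert to ozone.

Step 3
Reactants: 4 (4S)-4-methyl-6-(phenylsulfonyl)hexanal
Product: 5 (6S)-2,6-dimethyl-8-(phenylsulfonyl)oct-1-en-3-ol (both carbinol epimers)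
Conditions: CH2=C(CH3)MgBr, THF, −78 → 0 °C; aq. NH4Cl
Reagents that add atoms: isopropenylmagnesium bromide, CC(=C)[Mg]Br
Why: Grignard 1,2-addition to the aldehyde is much faster at low temperature than deprotonation next to the sulfone; the new carbinol centre is erased in step 5, so its configuration does not matter.

Step 4
Reactants: 5 (6S)-2,6-dimethyl-8-(phenylsulfonyl)oct-1-en-3-ol
Product: 6 (4S)-4-methyl-1-(1-methylcyclopropyl)-6-(phenylsulfonyl)hexan-1-ol (both carbinol epimers)
Conditions: Et2Zn, CH2I2, CH2Cl2, 0 °C → rt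
Reagents that add atoms: diiodomethane, ICI
Why: Hydroxyl-directed Simmons–Smith cyclopropanation (Furukawa variant) of the 1,1-disubstituted allylic alcohol should be fast and clean, since no other olefin is present.

Step 5
Reactants: 6 (4S)-4-methyl-1-(1-methylcyclopropyl)-6-(phenylsulfonyl)hexan-1-ol
Product: 8 [(3S,6E)-9-bromo-3,7-dimethylnon-6-en-1-yl]sulfonylbenzene, via cyclopropylcarbinyl bromide 7 (not isolated)
Conditions: PBr3, LiBr, 2,4,6-collidine, Et2O, −30 → 0 °C; then ZnBr2, Et2O, 0 °C
Reagents that add atoms: phosphorus tribromide, BrP(Br)Br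
Why: Brady–Julia–Johnson cyclopropylcarbinyl-to-homoallyl rearrangement: ZnBr2 ionises the secondary bromide, the chain lies on the methyl side of the bisected cation and bromide opens the ring, which should give mainly the E-trisubstituted C11=C12 olefin with C13 and C14 in place.

Step 6
Reactants: 8 [(3S,6E)-9-bromo-3,7-dimethylnon-6-en-1-yl]sulfonylbenzene
Product: 9 [(3S,6E)-9-iodo-3,7-dimethylnon-6-en-1-yl]sulfonylbenzene
Conditions: NaI, acetone, reflux
Reagents that add atoms: sodium iodide, [Na+].[I-]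
Why: Finkelstein exchange at the unhindered primary carbon should supply the more reactive iodide needed for the hindered enolate in step 8.

Step 7
Reactants: 10 (S)-2-hydroxy-3-methylbutanoic acid
Product: 11 (2S,5S)-2-tert-butyl-5-isopropyl-1,3-dioxolan-4-one (cis)
Conditions: t-BuCHO, TsOH (cat.), H2SO4 (cat.), pentane, reflux, Dean–Stark; recrystallisation
Reagents that add atoms: pivalaldehyde, CC(C)(C)C=O
Why: Acetalisation under thermodynamic control should favour the cis dioxolanone, whose acetal centre stores the chirality of C1 (self-regeneration of stereocentres).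

Step 8
Reactants: 11 (2S,5S)-2-tert-butyl-5-isopropyl-1,3-dioxolan-4-one; 9 [(3S,6E)-9-iodo-3,7-dimethylnon-6-en-1-yl]sulfonylbenzene
Product: 13 (2S,5S)-2-tert-butyl-5-[(3E,7S)-3,7-dimethyl-9-(phenylsulfonyl)non-3-en-1-yl]-5-isopropyl-1,3-dioxolan-4-one, via lithium enolate 12 (not isolated)
Conditions: LDA (0.95 equiv), THF, −78 °C; then 9, DMPU, −78 → −20 °C
Reagents that add atoms: none
Why: Enolate alkylation with self-regeneration of the stereocentre: the iodide approaches the planar enolate anti to the tert-butyl group, so the chain takes the place of the former hydrogen and quaternary C1 is set with retention (S); the slight deficit of base keeps the sulfone CH2 protonated.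

Step 9
Reactants: 13 alkylated dioxolanone
Product: 14 (2S,5E,9S)-5,9-dimethyl-11-(phenylsulfonyl)-2-(propan-2-yl)undec-5-ene-1,2-diol
Conditions: LiAlH4, THF, 0 °C; Rochelle salt
Reagents that add atoms: none
Why: Hydride reduction of the lactone-acetal should release the C2 primary and C1 tertiary hydroxyls; the sulfone and the olefin are inert at 0 °C.

Step 10
Reactants: 14 diol
Product: 17 (2S,5E,9S)-5,9-dimethyl-11-(phenylsulfonyl)-1-[(1-phenyl-1H-tetrazol-5-yl)sulfanyl]-2-(propan-2-yl)undec-5-en-2-ol, via primary tosylate 15 (not isolated), via terminal epoxide 16 (not isolated)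
Conditions: TsCl, Et3N, DMAP (cat.), CH2Cl2, 0 °C; solvent exchange; then 1-phenyl-1H-tetrazole-5-thiol, K2CO3, DMF, 50 °C
Reagents that add atoms: 1-phenyl-1H-tetrazole-5-thiol, SC1=NN=NN1c1ccccc1
Why: Selective sulfonylation of the primary hydroxyl, base-induced closure to the 2,2-disubstituted epoxide and thiolate opening at its CH2 terminus should place sulfur on C2 without touching the C1 stereocentre.

Step 11
Reactants: 17 hydroxy sulfide
Product: 18 (2S,5E,9S)-5,9-dimethyl-11-(phenylsulfonyl)-1-[(1-phenyl-1H-tetrazol-5-yl)sulfonyl]-2-(propan-2-yl)undec-5-en-2-ol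
Conditions: (NH4)6Mo7O24·4H2O (cat.), 30% H2O2, EtOH, 0 °C → rt
Reagents that add atoms: hydrogen peroxide, OO
Why: Molybdate-catalysed peroxide oxidation takes sulfides to sulfones much faster than it epoxidises an unactivated trisubstituted olefin.

Step 12
Reactants: 18 hydroxy bis-sulfone
Product: 19 triethylsilyl ether of 18 (C1–OSiEt3)
Conditions: Et3SiOTf, 2,6-lutidine, CH2Cl2, −78 → 0 °C
Reagents that add atoms: triethylsilyl trifluoromethanesulfonate, CC[Si](CC)(CC)OS(=O)(=O)C(F)(F)F
Why: Silylation of the tertiary hydroxyl is needed because a free β-alkoxide would attack the tetrazole (Smiles rearrangement) and destroy the sulfone under the olefination conditions.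

Step 13
Reactants: 20 (R)-2-methylglycidol
Product: 21 (S)-2-methyloxirane-2-carbaldehyde
Conditions: Dess–Martin periodinane, NaHCO3, CH2Cl2, 0 °C → rt; filtered solution used at once
Reagents that add atoms: none
Why: Buffered Dess–Martin oxidation should give the volatile epoxy aldehyde, which has no α-hydrogen and so cannot epimerise at the future C4.

Step 14
Reactants: 19 silyl-protected tetrazolyl sulfone; 21 (S)-2-methyloxirane-2-carbaldehyde
Product: 22 triethylsilyl ether of (1E,3S,6E,10S)-6,10-dimethyl-1-[(2R)-2-methyloxiran-2-yl]-12-(phenylsulfonyl)-3-(propan-2-yl)dodeca-1,6-dien-3-ol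
Conditions: KHMDS added to 19 and 21 (3 equiv), DME, −78 °C → rt
Reagents that add atoms: none
Why: Julia–Kocienski olefination: the base metalates only the more acidic tetrazolyl sulfone CH2; addition to the non-enolisable aldehyde, Smiles rearrangement and loss of SO2 and tetrazolate should give the E C2=C3 olefin between the two fully substituted carbons; the Barbier mode keeps the β-silyloxy carbanion short-lived.

Step 15
Reactants: 22 acyclic epoxy sulfone
Product: 24 (1S,2E,4S,8S,11E)-4,8,12-trimethyl-6-(phenylsulfonyl)-1-(propan-2-yl)-1-(triethylsilyloxy)cyclotetradeca-2,11-dien-4-ol (C6 epimers), via lithiated sulfone 23 (not isolated)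
Conditions: LDA (1.2 equiv), THF, −78 °C; dilution to 2 mM with THF/DMPU, −78 → 25 °C; aq. NH4Cl
Reagents that add atoms: none
Why: Intramolecular alkylation of the α-sulfonyl carbanion by the primary C5 terminus of the vinyl epoxide closes the 14-membered ring (C5–C6), the ring closure by sulfur-stabilised carbanion and epoxide that is established for cembrane rings; C4 keeps its configuration because its C–O bond is not broken, and the thermally stable carbanion allows slow cyclisation at high dilution.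

Step 16
Reactants: 24 macrocyclic hydroxy sulfone
Product: 26 (1S,2E,4S,8S,11E)-4-hydroxy-4,8,12-trimethyl-1-(propan-2-yl)-1-(triethylsilyloxy)cyclotetradeca-2,11-dien-6-one, via dilithio sulfone 25 (not isolated)
Conditions: LDA (2.3 equiv), THF, −78 → −40 °C; then Me3SiOOSiMe3, −78 °C; aq. NH4Cl at −78 °C
Reagents that add atoms: bis(trimethylsilyl) peroxide, C[Si](C)(C)OO[Si](C)(C)C
Why: Oxidative desulfonylation: the α-sulfonyl carbanion is oxygenated by the silyl peroxide and the α-oxy sulfone collapses to the C6 ketone with loss of sulfinate; the cold quench prevents retro-aldol cleavage of the lithium aldolate.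

Step 17
Reactants: 26 silyl-protected hydroxy ketone
Product: 27 (1S,2E,4S,8S,11E)-1,4-dihydroxy-4,8,12-trimethyl-1-(propan-2-yl)cyclotetradeca-2,11-dien-6-one
Conditions: HF·pyridine, pyridine, THF, 0 °C → rt
Reagents that add atoms: none
Why: Buffered HF cleaves the hindered tertiary silyl ether without the basic fluoride that could trigger retro-aldol cleavage; it is used before the acid-labile epoxide is present.

Step 18
Reactants: 27 macrocyclic diol ketone
Product: 28 (1S,2E,4S,8S,11R,12R)-11,12-epoxy-1,4-dihydroxy-4,8,12-trimethyl-1-(propan-2-yl)cyclotetradec-2-en-6-one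
Conditions: D-fructose-derived Shi ketone (0.3 equiv), Oxone, K2CO3, Bu4NHSO4, Na2B4O7/Na2EDTA buffer, MeCN/dimethoxymethane, 0 °C; Et3N-washed silica
Reagents that add atoms: potassium peroxymonosulfate (Oxone), [K+].[O-]S(=O)(=O)OO
Why: Shi epoxidation: the chiral dioxirane attacks the electron-rich trisubstituted C11=C12 through a spiro transition state on the face that should give the (11R,12R) trans-epoxide by reagent control; C2=C3, flanked by two fully substituted carbinol carbons, is too hindered to compete.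

Step 19
Reactants: 28 epoxy diol ketone
Product: 29 (1S,2E,4S,8S,11R,12S)-4,11-dihydroxy-4,8,12-trimethyl-1-(propan-2-yl)-15-oxabicyclo[10.2.1]pentadec-2-en-6-one
Conditions: PPTS (0.2 equiv), CH2Cl2, 0 °C → rt
Reagents that add atoms: none
Why: Acid activation of the epoxide oxygen lets the C1 hydroxyl attack C12 from the side opposite the breaking C12–O bond, an SN2-like opening with advanced cleavage at the tertiary carbon; the closest known reaction type is the acid-catalysed cyclisation of 4,5-epoxy alcohols to 2-(1-hydroxyalkyl)oxolanes. The oxolane O15–C1–C14–C13–C12 closes in the 5-exo-tet mode across the 14-membered ring and turns the monocycle into the 15-oxabicyclo[10.2.1] core. C12 is the only centre that changes: backside attack inverts it to S, as dictated by the 12R epoxide, while C11 keeps its oxygen and R configuration and C1 keeps its C–O bond. The step needs attack at C12 and not at C11 (6-endo); this is secured because C12 bears positive charge better and because the exo path is the easier one with the C1 oxygen four atoms away. It also needs the C1 hydroxyl to outrun the C4 hydroxyl and the C6 carbonyl, which could only close rings of seven or more members, and an acid mild enough to spare the tertiary allylic alcohols and the β-hydroxy ketone, hence a pyridinium salt at 0 °C. The trans-epoxide can turn its oxygen to the outer face of the ring, so the inner C1 oxygen reaches the back of C12 and C2 and C11 end up cis on the oxolane.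

Step 20
Reactants: 29 deformyl compound
Product: 30 target, (1S,2E,4S,8S,11R,12S)-4-hydroxy-4,8,12-trimethyl-6-oxo-1-(propan-2-yl)-15-oxabicyclo[10.2.1]pentadec-2-en-11-yl formate
Conditions: acetic formic anhydride, pyridine, CH2Cl2, 0 °C
Reagents that add atoms: acetic formic anhydride, CC(=O)OC=O
Why: The mixed anhydride transfers the small formyl group to the secondary C11 hydroxyl; the tertiary C4 hydroxyl should not be acylated under these conditions.

**Compound list**
1 | (S)-citronellyl bromide, (6S)-8-bromo-2,6-dimethyloct-2-ene | BrCC[C@@H](C)CCC=C(C)C | starting material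
2 | (S)-citronellyl phenyl sulfone, [(3S)-3,7-dimethyloct-6-en-1-yl]sulfonylbenzene | O=S(=O)(c1ccccc1)CC[C@@H](C)CCC=C(C)C | intermediate
3 | secondary ozonide of 2 (1,2,4-trioxolane, not isolated) | O=S(=O)(c1ccccc1)CC[C@@H](C)CCC1OOC(C)(C)O1 | intermediate
4 | (4S)-4-methyl-6-(phenylsulfonyl)hexanal | O=S(=O)(c1ccccc1)CC[C@@H](C)CCC=O | intermediate
5 | (6S)-2,6-dimethyl-8-(phenylsulfonyl)oct-1-en-3-ol, carbinol epimers | O=S(=O)(c1ccccc1)CC[C@@H](C)CCC(O)C(C)=C | intermediate
6 | (4S)-4-methyl-1-(1-methylcyclopropyl)-6-(phenylsulfonyl)hexan-1-ol, carbinol epimers | O=S(=O)(c1ccccc1)CC[C@@H](C)CCC(O)C1(C)CC1 | intermediate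
7 | [(3S)-6-bromo-3-methyl-6-(1-methylcyclopropyl)hexyl]sulfonylbenzene (not isolated) | O=S(=O)(c1ccccc1)CC[C@@H](C)CCC(Br)C1(C)CC1 | intermediate
8 | [(3S,6E)-9-bromo-3,7-dimethylnon-6-en-1-yl]sulfonylbenzene | O=S(=O)(c1ccccc1)CC[C@@H](C)CC/C=C(\C)CCBr | intermediate
9 | [(3S,6E)-9-iodo-3,7-dimethylnon-6-en-1-yl]sulfonylbenzene | O=S(=O)(c1ccccc1)CC[C@@H](C)CC/C=C(\C)CCI | intermediate
10 | (S)-2-hydroxy-3-methylbutanoic acid | CC(C)[C@H](O)C(=O)O | starting material
11 | (2S,5S)-2-tert-butyl-5-isopropyl-1,3-dioxolan-4-one (cis) | CC(C)[C@@H]1O[C@H](C(C)(C)C)OC1=O | intermediate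
12 | lithium enolate of 11 (not isolated) | CC(C)C1=C([O-])O[C@@H](C(C)(C)C)O1.[Li+] | intermediate
13 | (2S,5S)-2-tert-butyl-5-[(3E,7S)-3,7-dimethyl-9-(phenylsulfonyl)non-3-en-1-yl]-5-isopropyl-1,3-dioxolan-4-one | CC(C)[C@]1(CC/C(C)=C/CC[C@H](C)CCS(=O)(=O)c2ccccc2)O[C@H](C(C)(C)C)OC1=O | intermediate
14 | (2S,5E,9S)-5,9-dimethyl-11-(phenylsulfonyl)-2-(propan-2-yl)undec-5-ene-1,2-diol | CC(C)[C@](O)(CO)CC/C(C)=C/CC[C@H](C)CCS(=O)(=O)c1ccccc1 | intermediate
15 | primary 4-methylbenzenesulfonate of 14 (not isolated) | CC(C)[C@](O)(COS(=O)(=O)c1ccc(C)cc1)CC/C(C)=C/CC[C@H](C)CCS(=O)(=O)c1ccccc1 | intermediate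
16 | (2S)-2-[(3E,7S)-3,7-dimethyl-9-(phenylsulfonyl)non-3-en-1-yl]-2-isopropyloxirane (not isolated) | CC(C)[C@]1(CO1)CC/C(C)=C/CC[C@H](C)CCS(=O)(=O)c2ccccc2 | intermediate
17 | (2S,5E,9S)-5,9-dimethyl-11-(phenylsulfonyl)-1-[(1-phenyl-1H-tetrazol-5-yl)sulfanyl]-2-(propan-2-yl)undec-5-en-2-ol | CC(C)[C@](O)(CSc1nnnn1-c1ccccc1)CC/C(C)=C/CC[C@H](C)CCS(=O)(=O)c1ccccc1 | intermediate
18 | (2S,5E,9S)-5,9-dimethyl-11-(phenylsulfonyl)-1-[(1-phenyl-1H-tetrazol-5-yl)sulfonyl]-2-(propan-2-yl)undec-5-en-2-ol | CC(C)[C@](O)(CS(=O)(=O)c1nnnn1-c1ccccc1)CC/C(C)=C/CC[C@H](C)CCS(=O)(=O)c1ccccc1 | intermediate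
19 | triethylsilyl ether of 18 | CC(C)[C@](O[Si](CC)(CC)CC)(CS(=O)(=O)c1nnnn1-c1ccccc1)CC/C(C)=C/CC[C@H](C)CCS(=O)(=O)c1ccccc1 | intermediate
20 | (R)-2-methylglycidol | OC[C@]1(C)CO1 | starting material
21 | (S)-2-methyloxirane-2-carbaldehyde | O=C[C@]1(C)CO1 | intermediate
22 | triethylsilyl ether of (1E,3S,6E,10S)-6,10-dimethyl-1-[(2R)-2-methyloxiran-2-yl]-12-(phenylsulfonyl)-3-(propan-2-yl)dodeca-1,6-dien-3-ol | CC(C)[C@](O[Si](CC)(CC)CC)(/C=C/[C@]1(C)CO1)CC/C(C)=C/CC[C@H](C)CCS(=O)(=O)c2ccccc2 | intermediate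
23 | α-lithio sulfone of 22 (not isolated) | CC(C)[C@](O[Si](CC)(CC)CC)(/C=C/[C@]1(C)CO1)CC/C(C)=C/CC[C@H](C)C[CH-]S(=O)(=O)c2ccccc2.[Li+] | intermediate
24 | (1S,2E,4S,8S,11E)-4,8,12-trimethyl-6-(phenylsulfonyl)-1-(propan-2-yl)-1-(triethylsilyloxy)cyclotetradeca-2,11-dien-4-ol, C6 epimers | CC(C)[C@]1(O[Si](CC)(CC)CC)/C=C/[C@@](C)(O)CC(S(=O)(=O)c2ccccc2)C[C@@H](C)CC/C=C(\C)CC1 | intermediate
25 | dilithio derivative of 24, C4 alkoxide and C6 carbanion (not isolated) | CC(C)[C@]1(O[Si](CC)(CC)CC)/C=C/[C@@](C)([O-])C[C-](S(=O)(=O)c2ccccc2)C[C@@H](C)CC/C=C(\C)CC1.[Li+].[Li+] | intermediate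
26 | (1S,2E,4S,8S,11E)-4-hydroxy-4,8,12-trimethyl-1-(propan-2-yl)-1-(triethylsilyloxy)cyclotetradeca-2,11-dien-6-one | CC(C)[C@]1(O[Si](CC)(CC)CC)/C=C/[C@@](C)(O)CC(=O)C[C@@H](C)CC/C=C(\C)CC1 | intermediate
27 | (1S,2E,4S,8S,11E)-1,4-dihydroxy-4,8,12-trimethyl-1-(propan-2-yl)cyclotetradeca-2,11-dien-6-one | CC(C)[C@]1(O)/C=C/[C@@](C)(O)CC(=O)C[C@@H](C)CC/C=C(\C)CC1 | intermediate
28 | (1S,2E,4S,8S,11R,12R)-11,12-epoxy-1,4-dihydroxy-4,8,12-trimethyl-1-(propan-2-yl)cyclotetradec-2-en-6-one | CC(C)[C@]1(O)/C=C/[C@@](C)(O)CC(=O)C[C@@H](C)CC[C@H]2O[C@]2(C)CC1 | intermediate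
29 | (1S,2E,4S,8S,11R,12S)-4,11-dihydroxy-4,8,12-trimethyl-1-(propan-2-yl)-15-oxabicyclo[10.2.1]pentadec-2-en-6-one | CC(C)[C@]12/C=C/[C@@](C)(O)CC(=O)C[C@@H](C)CC[C@@H](O)[C@](C)(CC1)O2 | intermediate
30 | (1S,2E,4S,8S,11R,12S)-4-hydroxy-4,8,12-trimethyl-6-oxo-1-(propan-2-yl)-15-oxabicyclo[10.2.1]pentadec-2-en-11-yl formate | CC(C)[C@]12/C=C/[C@@](C)(O)CC(=O)C[C@@H](C)CC[C@@H](OC=O)[C@](C)(CC1)O2 | target

Total step count: 20. Longest linear sequence: 18 steps (1–6, 8–12, 14–20).

**Steps most likely to fail**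

1. Step 15 (macrocyclisation). Intermolecular alkylation could outrun ring closure and give oligomers, or the base could isomerise the vinyl epoxide before the carbanion reaches it. The fallback closes the ring by olefination instead of alkylation; it sets out from 17 and comes back at 24. Silylation of 17 (Et3SiOTf, 2,6-lutidine) gives the triethylsilyl ether of the hydroxy sulfide F1. Separately, 20 is converted with NaH and 4-methoxybenzyl chloride into (S)-2-[(4-methoxybenzyloxy)methyl]-2-methyloxirane F2. Lithiation of the phenyl sulfone of F1 (LDA, THF, −78 °C) and intermolecular opening of F2 at its CH2 terminus (DMPU, 0 °C) forms C5–C6 without any dilution problem and gives the coupled hydroxy sulfone F3. Molybdate/H2O2 oxidises the sulfide to the tetrazolyl sulfone F4, DDQ removes the benzyl ether to give the C3,C4-diol F5, and TEMPO/PhI(OAc)2 oxidises the primary hydroxyl to the α-hydroxy aldehyde F6. KHMDS (2.2 equiv, DME, 2 mM) then closes the ring at C2=C3 by intramolecular Julia–Kocienski olefination and should give 24.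

2. Step 8 (quaternary C1 by enolate alkylation). The SN2 reaction of the hindered enolate with an unactivated iodide may be too slow, so that elimination of HI from 9 and decay of the enolate on warming take over. The fallback replaces the alkylation by an aldol addition, which the same enolate undergoes readily, followed by deoxygenation; it sets out from 9 and 11 and comes back at 13. Iodide 9 is oxidised with anhydrous trimethylamine N-oxide in DMSO to (3E,7S)-3,7-dimethyl-9-(phenylsulfonyl)non-3-enal F7, used at once. Enolate 12 (from 11) adds to F7 at −78 °C, again anti to the tert-butyl group, and gives the C14-hydroxy dioxolanone F8 as carbinol epimers. Thiocarbonyldiimidazole converts F8 into the O-imidazolylthiocarbonyl derivative F9, and Barton–McCombie reduction (Bu3SnH, AIBN, toluene, 90 °C) removes the C14 oxygen to return 13.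

3. Step 19 (transannular etherification). Under acid the β-hydroxy ketone could undergo retro-aldol cleavage or dehydration to the dienone, or the C6 carbonyl could take part in the opening before the C1 hydroxyl closes the oxolane. The fallback keeps the same bond formation but runs it while C6 is still a sulfone, so none of these processes is possible; it sets out from 24 and comes back at 29. HF·pyridine on 24 gives the macrocyclic diol sulfone F10. Shi epoxidation as in step 18 gives the (11R,12R)-epoxy diol sulfone F11. PPTS in CH2Cl2 closes the oxolane to the bicyclic sulfone F12 (free C4 and C11 hydroxyls). Oxidative desulfonylation of the trianion (LDA, 3.3 equiv; Me3SiOOSiMe3; −78 °C) then gives 29.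

Further compounds
F1 | step 15 | triethylsilyl ether of hydroxy sulfide 17 | CC(C)[C@](O[Si](CC)(CC)CC)(CSc1nnnn1-c1ccccc1)CC/C(C)=C/CC[C@H](C)CCS(=O)(=O)c1ccccc1
F2 | step 15 | (S)-2-[(4-methoxybenzyloxy)methyl]-2-methyloxirane | C[C@@]1(COCc2ccc(OC)cc2)CO1
F3 | step 15 | C5–C6 coupled hydroxy sulfone: F1 bearing CH2–C(CH3)(OH)–CH2O-(4-methoxybenzyl) on the sulfonyl carbon | CC(C)[C@](O[Si](CC)(CC)CC)(CSc1nnnn1-c1ccccc1)CC/C(C)=C/CC[C@H](C)CC(C[C@](C)(O)COCc1ccc(OC)cc1)S(=O)(=O)c1ccccc1
F4 | step 15 | tetrazolyl sulfone from F3 | CC(C)[C@](O[Si](CC)(CC)CC)(CS(=O)(=O)c1nnnn1-c1ccccc1)CC/C(C)=C/CC[C@H](C)CC(C[C@](C)(O)COCc1ccc(OC)cc1)S(=O)(=O)c1ccccc1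
F5 | step 15 | C3,C4-diol from F4 | CC(C)[C@](O[Si](CC)(CC)CC)(CS(=O)(=O)c1nnnn1-c1ccccc1)CC/C(C)=C/CC[C@H](C)CC(C[C@](C)(O)CO)S(=O)(=O)c1ccccc1
F6 | step 15 | C3 aldehyde (α-hydroxy aldehyde) from F5 | CC(C)[C@](O[Si](CC)(CC)CC)(CS(=O)(=O)c1nnnn1-c1ccccc1)CC/C(C)=C/CC[C@H](C)CC(C[C@](C)(O)C=O)S(=O)(=O)c1ccccc1
F7 | step 8 | (3E,7S)-3,7-dimethyl-9-(phenylsulfonyl)non-3-enal | O=CC/C(C)=C/CC[C@H](C)CCS(=O)(=O)c1ccccc1
F8 | step 8 | (2S,5R)-2-tert-butyl-5-[(3E,7S)-1-hydroxy-3,7-dimethyl-9-(phenylsulfonyl)non-3-en-1-yl]-5-isopropyl-1,3-dioxolan-4-one, carbinol epimers | CC(C)[C@]1(C(O)C/C(C)=C/CC[C@H](C)CCS(=O)(=O)c2ccccc2)O[C@H](C(C)(C)C)OC1=O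
F9 | step 8 | O-(imidazol-1-ylthiocarbonyl) derivative of F8 | CC(C)[C@]1(C(OC(=S)n2ccnc2)C/C(C)=C/CC[C@H](C)CCS(=O)(=O)c2ccccc2)O[C@H](C(C)(C)C)OC1=O
F10 | step 19 | (1S,2E,4S,8S,11E)-4,8,12-trimethyl-6-(phenylsulfonyl)-1-(propan-2-yl)cyclotetradeca-2,11-diene-1,4-diol | CC(C)[C@]1(O)/C=C/[C@@](C)(O)CC(S(=O)(=O)c2ccccc2)C[C@@H](C)CC/C=C(\C)CC1
F11 | step 19 | (11R,12R)-11,12-epoxide of F10 | CC(C)[C@]1(O)/C=C/[C@@](C)(O)CC(S(=O)(=O)c2ccccc2)C[C@@H](C)CC[C@H]3O[C@]3(C)CC1
F12 | step 19 | (1S,2E,4S,8S,11R,12S)-4,8,12-trimethyl-6-(phenylsulfonyl)-1-(propan-2-yl)-15-oxabicyclo[10.2.1]pentadec-2-ene-4,11-diol | CC(C)[C@]12/C=C/[C@@](C)(O)CC(S(=O)(=O)c3ccccc3)C[C@@H](C)CC[C@@H](O)[C@](C)(CC1)O2
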